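**Retrosynthetic overview**
- Target ⇐ its catechol bis-silyl ether ⇐ B-alkyl Suzuki union (Ar–CH2 bond of the bibenzyl) of a 6-bromochromene allylic alcohol with the 9-BBN adduct of a 2,3-bis(silyloxy)styrene.
- Allylic alcohol ⇐ (E)-selective allylic oxidation of the prenyl terminus of the bromochromene.
- Pyran ring (the only ring built; both benzene rings are bought) ⇐ enantioselective C2–O bond formation by dehydrative cyclisation of a racemic o-hydroxycinnamyl tertiary alcohol; this sets the quaternary stereocentre.
- That alcohol ⇐ Heck coupling of 4-bromo-2-iodophenol with racemic linalool; the styrene ⇐ 2,3-dihydroxybenzaldehyde by silylation and methylenation.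

Assumption: the three starting materials are catalogue chemicals, and because the sense of induction of the new catalyst in step 2 cannot be predicted with certainty, the catalyst antipode (from (R)- or (S)-BINOL) that gives the (S)-chromene is chosen after the first run.

The target's stereocentre is (S) (priorities O > C3 of the chromene > chain CH2 > CH3), and the side-chain olefin is (E).

**Step 1**
Reactants: 1 4-bromo-2-iodophenol; 2 (±)-linalool (3,7-dimethylocta-1,6-dien-3-ol)
Product: 3 (±)-(E)-4-bromo-2-(3-hydroxy-3,7-dimethylocta-1,6-dien-1-yl)phenol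
Conditions: Pd(OAc)2 (3 mol %), NaHCO3, n-Bu4NCl, DMF, 60 °C; chromatography on Et3N-washed silica
Reagents that add atoms: none
Why: A ligand-free Mizoroki–Heck reaction (Jeffery conditions) inserts Pd into C–I and not C–Br, adds to the unhindered vinyl group of linalool, and can only β-hydride-eliminate toward the benzylic carbon because the carbinol carbon bears no hydrogen, so the (E)-styrenyl tertiary alcohol results.

**Step 2**
Reactants: 3 (±)-(E)-4-bromo-2-(3-hydroxy-3,7-dimethylocta-1,6-dien-1-yl)phenol
Product: 5 (S)-6-bromo-2-methyl-2-(4-methylpent-3-en-1-yl)-2H-chromene, via ortho-quinone methide 4 (not isolated)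
Conditions: confined BINOL-derived imidodiphosphorimidate Brønsted acid (IDPi, N-triflyl core, 3,3′-aryl wings; 2–5 mol %), 5 Å MS, toluene, −60 °C
Reagents that add atoms: none
Why: Proposed new method: an enantioconvergent dehydrative oxa-cyclisation in which the strong confined acid ionises either enantiomer of the tertiary allylic alcohol to the same achiral o-hydroxycinnamyl cation/ortho-quinone methide 4, held as a hydrogen-bonded contact ion pair; rotation about the former C1=C2 bond gives the s-cis form and the C2–O bond then closes (oxa-6π/ion-pair collapse) on one face of the methyl/alkyl-substituted terminus inside the catalyst pocket, which must tell methyl from the homoprenyl chain to set the (S) quaternary centre; the closest known reaction type is the chiral N-triflylphosphoramide-catalysed asymmetric intramolecular allylic substitution of 2-(3-aryl-3-hydroxyalk-1-enyl)phenols to 2-aryl-2-alkyl-2H-chromenes, extended here to a dialkyl carbinol by using a confined anion of the kind known to discriminate small alkyl groups.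

**Step 3**
Reactants: 5 (S)-6-bromo-2-methyl-2-(4-methylpent-3-en-1-yl)-2H-chromene
Product: 6 (S,E)-5-(6-bromo-2-methyl-2H-chromen-2-yl)-2-methylpent-2-en-1-ol
Conditions: SeO2 (0.3 equiv), t-BuOOH, salicylic acid (cat.), CH2Cl2, rt
Reagents that add atoms: selenium dioxide, O=[Se]=O (catalytic oxygen carrier); tert-butyl hydroperoxide, CC(C)(C)OO (stoichiometric oxygen source)
Why: Riley allylic oxidation (ene reaction then [2,3]-sigmatropic shift) oxidises at the more substituted terminus of the only olefin that has allylic hydrogens, selectively at the methyl trans to the chain, giving the (E)-allylic alcohol without touching the chromene olefin or the stereocentre.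

**Step 4**
Reactants: 7 2,3-dihydroxybenzaldehyde
Product: 8 2,3-bis(tert-butyldimethylsilyloxy)benzaldehyde
Conditions: TBSCl, imidazole, DMF, rt
Reagents that add atoms: tert-butyldimethylsilyl chloride (TBSCl), CC(C)(C)[Si](C)(C)Cl
Why: Imidazole-promoted O-silylation caps both phenols with a group that survives ylide, borane and Pd chemistry and comes off with fluoride at the end.

**Step 5**
Reactants: 8 2,3-bis(tert-butyldimethylsilyloxy)benzaldehyde
Product: 9 1,2-bis(tert-butyldimethylsilyloxy)-3-vinylbenzene
Conditions: Ph3PCH3Br (1.3 equiv), KOt-Bu (1.25 equiv), THF, 0 °C → rt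
Reagents that add atoms: methyltriphenylphosphonium bromide, C[P+](c1ccccc1)(c1ccccc1)c1ccccc1.[Br-]
Why: Wittig methylenation of the aldehyde with a non-stabilised ylide, made with a slight deficit of base so that no free alkoxide attacks the aryl silyl ethers.

**Step 6**
Reactants: 9 1,2-bis(tert-butyldimethylsilyloxy)-3-vinylbenzene; 6 (S,E)-5-(6-bromo-2-methyl-2H-chromen-2-yl)-2-methylpent-2-en-1-ol
Product: 11 (S,E)-5-(6-{2-[2,3-bis(tert-butyldimethylsilyloxy)phenyl]ethyl}-2-methyl-2H-chromen-2-yl)-2-methylpent-2-en-1-ol, via alkylborane 10 (not isolated)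
Conditions: 9 (1.4 equiv), 9-BBN (1.3 equiv), THF, 0 °C → rt; then 6 (1.0 equiv), Pd(dppf)Cl2 (5 mol %), 3 M aq K3PO4, THF, 50 °C, degassed
Reagents that add atoms: none
Why: Anti-Markovnikov hydroboration of the styrene followed by B-alkyl Suzuki–Miyaura coupling with the aryl bromide forms the bibenzyl without any hydrogenation; the styrene is in excess over B–H so no borane is left to attack the chromene or side-chain olefins, and the basic conditions leave the stereocentre alone.

**Step 7**
Reactants: 11 (S,E)-5-(6-{2-[2,3-bis(tert-butyldimethylsilyloxy)phenyl]ethyl}-2-methyl-2H-chromen-2-yl)-2-methylpent-2-en-1-ol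
Product: 12 3-{2-[(2S)-2-[(3E)-5-hydroxy-4-methylpent-3-en-1-yl]-2-methyl-2H-chromen-6-yl]ethyl}benzene-1,2-diol (CNP0267525.1)
Conditions: TBAF, AcOH (1:1, 2.5 equiv each), THF, 0 °C, argon
Reagents that add atoms: none
Why: Fluoride-driven cleavage of both aryl silyl ethers, buffered with acetic acid so the catechol is released as the neutral diol and not the air-sensitive catecholate; the chromene, allylic alcohol and stereocentre are unaffected.

**Compound list**
1 | 4-bromo-2-iodophenol | Oc1ccc(Br)cc1I | starting material
2 | (±)-linalool | C=CC(C)(O)CCC=C(C)C | starting material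
3 | (±)-(E)-4-bromo-2-(3-hydroxy-3,7-dimethylocta-1,6-dien-1-yl)phenol (racemic at the carbinol) | Oc1ccc(Br)cc1/C=C/C(C)(O)CCC=C(C)C | intermediate
4 | 4-bromo-6-(3,7-dimethylocta-2,6-dien-1-ylidene)cyclohexa-2,4-dien-1-one (ortho-quinone methide; double-bond geometries equilibrating, not fixed) | O=C1C=CC(Br)=CC1=CC=C(C)CCC=C(C)C | intermediate (not isolated)
5 | (S)-6-bromo-2-methyl-2-(4-methylpent-3-en-1-yl)-2H-chromene | CC(C)=CCC[C@@]1(C)C=Cc2cc(Br)ccc2O1 | intermediate
6 | (S,E)-5-(6-bromo-2-methyl-2H-chromen-2-yl)-2-methylpent-2-en-1-ol | C/C(=C\CC[C@@]1(C)C=Cc2cc(Br)ccc2O1)CO | intermediate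
7 | 2,3-dihydroxybenzaldehyde | O=Cc1cccc(O)c1O | starting material
8 | 2,3-bis(tert-butyldimethylsilyloxy)benzaldehyde | O=Cc1cccc(O[Si](C)(C)C(C)(C)C)c1O[Si](C)(C)C(C)(C)C | intermediate
9 | 1,2-bis(tert-butyldimethylsilyloxy)-3-vinylbenzene | C=Cc1cccc(O[Si](C)(C)C(C)(C)C)c1O[Si](C)(C)C(C)(C)C | intermediate
10 | 9-{2-[2,3-bis(tert-butyldimethylsilyloxy)phenyl]ethyl}-9-borabicyclo[3.3.1]nonane | CC(C)(C)[Si](C)(C)Oc1cccc(CCB2C3CCCC2CCC3)c1O[Si](C)(C)C(C)(C)C | intermediate (not isolated)
11 | (S,E)-5-(6-{2-[2,3-bis(tert-butyldimethylsilyloxy)phenyl]ethyl}-2-methyl-2H-chromen-2-yl)-2-methylpent-2-en-1-ol | C/C(=C\CC[C@@]1(C)C=Cc2cc(CCc3cccc(O[Si](C)(C)C(C)(C)C)c3O[Si](C)(C)C(C)(C)C)ccc2O1)CO | intermediate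
12 | 3-{2-[(2S)-2-[(3E)-5-hydroxy-4-methylpent-3-en-1-yl]-2-methyl-2H-chromen-6-yl]ethyl}benzene-1,2-diol | C/C(=C\CC[C@@]1(C)C=Cc2cc(CCc3cccc(O)c3O)ccc2O1)CO | target

**Totals**
Total step count: 7. Longest linear sequence: 5 (steps 1, 2, 3, 6, 7).

**Steps most likely to fail**

Step 2 (the proposed new step). The catalyst must distinguish a methyl from a primary alkyl group at the cation terminus, which is untested. Background racemic closure by adventitious acid and cation–olefin side reactions of the prenyl group are the other dangers. Fallback with known chemistry: it sets out from 3, which is cyclised without asymmetric induction (PPTS cat., CH2Cl2, rt) to racemic 6-bromo-2-methyl-2-(4-methylpent-3-en-1-yl)-2H-chromene F1. The racemate is resolved by preparative chiral SFC on a polysaccharide carbamate phase, setting aside (R)-6-bromo-2-methyl-2-(4-methylpent-3-en-1-yl)-2H-chromene F2. The (S)-enantiomer collected is 5, where the route is rejoined.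

Step 3. Selenium dioxide oxidations of prenyl termini usually stop at moderate conversion and over-oxidise in part to the enal. Fallback: it sets out from 5, which undergoes olefin cross-metathesis with methacrolein (Hoveyda–Grubbs II, CH2Cl2, 40 °C), losing isobutene, to give (S,E)-5-(6-bromo-2-methyl-2H-chromen-2-yl)-2-methylpent-2-enal F3. Luche reduction (NaBH4, CeCl3·7H2O, MeOH, 0 °C) then returns to the route at 6.

Step 6. The aqueous base may strip some aryl silyl ether, and oxidative addition into the electron-rich aryl bromide may be slow enough for the borane to decompose first. Partly desilylated product is still usable, since step 7 removes the groups anyway. Fallback: it sets out from 9, whose borane 10 is oxidised instead of coupled (NaBO3·4H2O, THF/H2O, rt) to 2-[2,3-bis(tert-butyldimethylsilyloxy)phenyl]ethan-1-ol F4. An Appel reaction (CBr4, PPh3, CH2Cl2, 0 °C) gives 1-(2-bromoethyl)-2,3-bis(tert-butyldimethylsilyloxy)benzene F5. This is joined to aryl bromide 6 by base-free nickel-catalysed reductive cross-electrophile coupling (NiBr2·glyme, 4,4′-di-tert-butyl-2,2′-bipyridine, Zn, NaI, DMA, 60 °C), returning to the route at 11.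

**Further compounds**
F1 | step 2 | (±)-6-bromo-2-methyl-2-(4-methylpent-3-en-1-yl)-2H-chromene (racemate) | CC(C)=CCCC1(C)C=Cc2cc(Br)ccc2O1
F2 | step 2 | (R)-6-bromo-2-methyl-2-(4-methylpent-3-en-1-yl)-2H-chromene | CC(C)=CCC[C@]1(C)C=Cc2cc(Br)ccc2O1
F3 | step 3 | (S,E)-5-(6-bromo-2-methyl-2H-chromen-2-yl)-2-methylpent-2-enal | C/C(=C\CC[C@@]1(C)C=Cc2cc(Br)ccc2O1)C=O
F4 | step 6 | 2-[2,3-bis(tert-butyldimethylsilyloxy)phenyl]ethan-1-ol | OCCc1cccc(O[Si](C)(C)C(C)(C)C)c1O[Si](C)(C)C(C)(C)C
F5 | step 6 | 1-(2-bromoethyl)-2,3-bis(tert-butyldimethylsilyloxy)benzene | BrCCc1cccc(O[Si](C)(C)C(C)(C)C)c1O[Si](C)(C)C(C)(C)C
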